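Everything rests on cutting the pyran ring at C4–C4a. The key step exploits that C3 lies between two methylene carbons, C2 on O1 and C4 on C4a of ring A, so C2–C3–C4 plus ring B is a prochiral 2-arylpropane-1,3-diol. A lipase differentiates the two CH2OH arms and thereby fixes C3. One arm is etherified by a ring A ortho-iodophenol and the other becomes CH2Br. The resulting precursor, an aryl iodide tethered through O1–C2–C3 to a primary bromide, undergoes iodine–lithium exchange and intramolecular alkylation. This forms C4–C4a and closes the chroman in one operation without touching C3. Debenzylation and phenol-selective oxidation of ring B give the quinone.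

Key step: step 16

Assumption: the lipase is taken to acetylate the pro-S hydroxymethyl group of the prochiral diol, the usual sense for this enzyme family with 2-substituted propane-1,3-diols. The sense is to be confirmed on the monoacetate before it is carried on.

Step 1
Reactants: 1 1,2,3,4-tetramethoxybenzene
Product: 4 2,3,4,5-tetramethoxyphenol, via aryllithium 2 (not isolated), via arylboronate 3 (not isolated)
Conditions: n-BuLi, TMEDA, THF, 0 °C; B(OMe)3, −78 °C to rt; AcOH, 30% aq. H2O2, 0 °C to rt
Reagents that add atoms: hydrogen peroxide, OO; n-butyllithium, [Li]CCCC (lithium of 2 only); trimethyl borate, COB(OC)OC (boron and methoxy groups of 3 only)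
Why: Directed ortho-lithiation next to a terminal methoxy group (the two free ring positions are equivalent), borylation and peroxide-induced aryl migration from boron to oxygen form the standard one-pot hydroxylation of an arene, so the fifth oxygen of ring B enters without a regiochemical choice.

Step 2
Reactants: 4 2,3,4,5-tetramethoxyphenol; 5 allyl bromide
Product: 6 1-(allyloxy)-2,3,4,5-tetramethoxybenzene
Conditions: K2CO3, acetone, reflux
Reagents that add atoms: none
Why: Williamson ether synthesis, in which the phenoxide displaces bromide from the reactive allylic halide in an SN2 reaction.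

Step 3
Reactants: 6 1-(allyloxy)-2,3,4,5-tetramethoxybenzene
Product: 7 2-allyl-3,4,5,6-tetramethoxyphenol
Conditions: N,N-diethylaniline, 200 °C, argon
Reagents that add atoms: none
Why: Aromatic Claisen rearrangement, whose [3,3]-sigmatropic shift can end in rearomatisation only at the one unsubstituted ortho carbon, so the bond between ring B and the future C3 forms at a single position.

Step 4
Reactants: 7 2-allyl-3,4,5,6-tetramethoxyphenol
Product: 8 1-allyl-2-(benzyloxy)-3,4,5,6-tetramethoxybenzene
Conditions: BnBr, K2CO3, DMF, rt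
Reagents that add atoms: benzyl bromide, BrCc1ccccc1
Why: Williamson benzylation masks the phenol that will later trigger quinone formation, and the benzyl ether withstands every oxidant, hydride, base and organolithium used up to step 16.

Step 5
Reactants: 8 1-allyl-2-(benzyloxy)-3,4,5,6-tetramethoxybenzene
Product: 10 2-[2-(benzyloxy)-3,4,5,6-tetramethoxyphenyl]acetaldehyde, via vicinal diol 9 (not isolated)
Conditions: OsO4 (cat.), NaIO4, 2,6-lutidine, dioxane–H2O, rt
Reagents that add atoms: sodium periodate, [Na+].[O-]I(=O)(=O)=O (terminal oxygen source); osmium tetroxide, O=[Os](=O)(=O)=O (oxygen carrier)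
Why: Lemieux–Johnson oxidation, in which catalytic dihydroxylation of the only alkene and periodate cleavage of diol 9 remove the terminal carbon under near-neutral conditions that spare the fully substituted arene and the benzyl ether.

Step 6
Reactants: 10 2-[2-(benzyloxy)-3,4,5,6-tetramethoxyphenyl]acetaldehyde
Product: 11 2-[2-(benzyloxy)-3,4,5,6-tetramethoxyphenyl]acetic acid
Conditions: NaClO2, NaH2PO4, 2-methyl-2-butene, t-BuOH–H2O, 0 °C to rt
Reagents that add atoms: sodium chlorite, [Na+].[O-]Cl=O
Why: Pinnick oxidation converts the enolisable aldehyde to the acid at buffered pH, with 2-methyl-2-butene trapping the hypochlorous acid that could otherwise attack ring B.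

Step 7
Reactants: 11 2-[2-(benzyloxy)-3,4,5,6-tetramethoxyphenyl]acetic acid
Product: 12 methyl 2-[2-(benzyloxy)-3,4,5,6-tetramethoxyphenyl]acetate
Conditions: MeI, K2CO3, DMF, rt
Reagents that add atoms: iodomethane, CI
Why: SN2 O-methylation of the carboxylate is an esterification that keeps acid away from the benzyl ether.

Step 8
Reactants: 12 methyl 2-[2-(benzyloxy)-3,4,5,6-tetramethoxyphenyl]acetate; 13 dimethyl carbonate
Product: 14 dimethyl 2-[2-(benzyloxy)-3,4,5,6-tetramethoxyphenyl]malonate
Conditions: NaH, THF, reflux; then cold dilute HCl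
Reagents that add atoms: none
Why: Crossed Claisen condensation, in which the ester enolate is methoxycarbonylated by non-enolisable dimethyl carbonate and deprotonation of the arylmalonate pulls the equilibrium over, adding the third carbon of the C2–C3–C4 unit.

Step 9
Reactants: 14 dimethyl 2-[2-(benzyloxy)-3,4,5,6-tetramethoxyphenyl]malonate
Product: 15 2-[2-(benzyloxy)-3,4,5,6-tetramethoxyphenyl]propane-1,3-diol
Conditions: LiAlH4, THF, 0 °C to rt (14 added slowly to the hydride); aqueous work-up
Reagents that add atoms: none
Why: Hydride reduction of both ester groups gives the prochiral 2-arylpropane-1,3-diol, and slow addition of 14 to excess LiAlH4 in the cold keeps enolate formation and elimination low.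

Step 10
Reactants: 15 2-[2-(benzyloxy)-3,4,5,6-tetramethoxyphenyl]propane-1,3-diol; 16 vinyl acetate
Product: 17 (S)-2-[2-(benzyloxy)-3,4,5,6-tetramethoxyphenyl]-3-hydroxypropyl acetate
Conditions: Amano lipase PS (immobilised), t-BuOMe, 30 °C, stopped before diacetate builds up
Reagents that add atoms: none
Why: Enzymatic desymmetrisation by irreversible transesterification, in which the chiral acyl-enzyme acetylates only the pro-S hydroxymethyl group, making C3 a stereocentre of S configuration, while tautomerisation of the released vinyl alcohol prevents the back reaction.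

Step 11
Reactants: 18 2,3,4-trimethoxybenzaldehyde
Product: 20 2,3,4-trimethoxyphenol, via aryl formate 19 (not isolated)
Conditions: 30% aq. H2O2, H2SO4 (cat.), MeOH, rt
Reagents that add atoms: hydrogen peroxide, OO
Why: Dakin oxidation under acid catalysis, in which the peroxide adduct of the aldehyde undergoes migration of the electron-rich aryl group to oxygen and formate 19 is methanolysed in the same flask.

Step 12
Reactants: 20 2,3,4-trimethoxyphenol
Product: 21 6-iodo-2,3,4-trimethoxyphenol
Conditions: I2 (1.0 equiv), NaHCO3, THF–H2O, 0 °C, dark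
Reagents that add atoms: iodine, II
Why: Electrophilic aromatic iodination through the phenoxide, whose oxygen outweighs the methoxy donors and whose para position is blocked, so substitution goes to C6, the only free ortho carbon and the future C4a.

Step 13
Reactants: 17 (S)-2-[2-(benzyloxy)-3,4,5,6-tetramethoxyphenyl]-3-hydroxypropyl acetate; 21 6-iodo-2,3,4-trimethoxyphenol
Product: 22 (S)-2-[2-(benzyloxy)-3,4,5,6-tetramethoxyphenyl]-3-(6-iodo-2,3,4-trimethoxyphenoxy)propyl acetate
Conditions: PPh3, DIAD, THF, 0 °C to rt
Reagents that add atoms: none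
Why: Mitsunobu reaction, in which the primary alcohol is activated as its alkoxyphosphonium ion and displaced by the acidic iodophenol at C2, a carbon that is not stereogenic, so C3 keeps its configuration and the acetate stays in place under the neutral conditions.

Step 14
Reactants: 22 (S)-2-[2-(benzyloxy)-3,4,5,6-tetramethoxyphenyl]-3-(6-iodo-2,3,4-trimethoxyphenoxy)propyl acetate
Product: 23 (R)-2-[2-(benzyloxy)-3,4,5,6-tetramethoxyphenyl]-3-(6-iodo-2,3,4-trimethoxyphenoxy)propan-1-ol
Conditions: K2CO3 (0.2 equiv), MeOH, 0 °C to rt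
Reagents that add atoms: none
Why: Base-catalysed transesterification (methanolysis) removes the acetate without affecting the aryl iodide, the ethers or C3, and the descriptor reads R only because the CIP ranking of the two arms changes.

Step 15
Reactants: 23 (R)-2-[2-(benzyloxy)-3,4,5,6-tetramethoxyphenyl]-3-(6-iodo-2,3,4-trimethoxyphenoxy)propan-1-ol
Product: 24 (S)-1-(benzyloxy)-2-[1-bromo-3-(6-iodo-2,3,4-trimethoxyphenoxy)propan-2-yl]-3,4,5,6-tetramethoxybenzene
Conditions: CBr4, PPh3, CH2Cl2, 0 °C; used at once
Reagents that add atoms: tetrabromomethane, BrC(Br)(Br)Br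
Why: Appel reaction, in which bromide displaces the alkoxyphosphonium ion in an SN2 reaction at C4 under cold, neutral conditions that keep the two flanking ortho-alkoxy groups of ring B from taking part, which is also why the bromide is made last.

Step 16
Reactants: 24 (S)-1-(benzyloxy)-2-[1-bromo-3-(6-iodo-2,3,4-trimethoxyphenoxy)propan-2-yl]-3,4,5,6-tetramethoxybenzene
Product: 26 (S)-3-[2-(benzyloxy)-3,4,5,6-tetramethoxyphenyl]-6,7,8-trimethoxychroman, via aryllithium 25 (not isolated)
Conditions: n-BuLi (1.05 equiv), THF (0.01 mol/L), −100 °C, 15 min; then to 0 °C; aq. NH4Cl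
Reagents that add atoms: n-butyllithium, [Li]CCCC (lithium of 25 only)
Why: n-BuLi attacks the iodine atom of 24 through an iodine ate complex and delivers lithium to C4a far below the temperature at which it reacts at other sites, which gives aryllithium 25, stabilised by the adjacent O1. On warming, the carbanionic C4a displaces bromide from C4 in an intramolecular SN2 reaction; this is the Parham cyclization (anionic cycloalkylation), whose closest precedent is the conversion of ortho-halophenyl 3-halopropyl ethers to chromans. The pyran ring closes in the 6-exo-tet mode and C4–C4a is the only skeletal bond formed. No stereocentre is created: C3 takes no part, its hydrogen next to a twisted, electron-rich aryl group is too weakly acidic for 25 to remove, and so the configuration set in step 10 is carried through unchanged. The selectivity needed is exchange at the arene in the presence of a primary bromide and a benzyl ether, and the substrate secures it by carrying the fast-exchanging iodide on ring A and the slow-reacting bromide on C4, while one equivalent of n-BuLi (not t-BuLi, which would lithiate the OCH2Ph group) is used up before it can act as a base. High dilution lets ring closure outrun butylation of 25 by the 1-iodobutane that the exchange releases.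

Step 17
Reactants: 26 (S)-3-[2-(benzyloxy)-3,4,5,6-tetramethoxyphenyl]-6,7,8-trimethoxychroman
Product: 27 (S)-2,3,4,5-tetramethoxy-6-(6,7,8-trimethoxychroman-3-yl)phenol
Conditions: H2 (1 atm), Pd/C, EtOAc–EtOH, rt
Reagents that add atoms: none
Why: Catalytic hydrogenolysis cleaves only the benzylic carbon–oxygen bond, since no halogen, alkene or other reducible group is left.

Step 18
Reactants: 27 (S)-2,3,4,5-tetramethoxy-6-(6,7,8-trimethoxychroman-3-yl)phenol
Product: 28 (S)-2,3,5-trimethoxy-6-(6,7,8-trimethoxychroman-3-yl)cyclohexa-2,5-diene-1,4-dione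
Conditions: PhI(OAc)2 (1.1 equiv), MeCN–H2O, 0 °C
Reagents that add atoms: water, O
Why: Oxidative demethylation of a para-methoxyphenol by a trivalent iodine reagent, in which ligand exchange needs the free hydroxyl group, so only ring B is oxidised, water adds at the methoxy-bearing para carbon and loss of methanol gives the 1,4-quinone while the fully etherified ring A is left alone.

Compound list
1 | 1,2,3,4-tetramethoxybenzene | COc1ccc(OC)c(OC)c1OC | starting material
2 | (2,3,4,5-tetramethoxyphenyl)lithium (formed in the flask) | [Li]c1cc(OC)c(OC)c(OC)c1OC | intermediate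
3 | dimethyl (2,3,4,5-tetramethoxyphenyl)boronate (formed in the flask) | COB(OC)c1cc(OC)c(OC)c(OC)c1OC | intermediate
4 | 2,3,4,5-tetramethoxyphenol | Oc1cc(OC)c(OC)c(OC)c1OC | intermediate
5 | allyl bromide | C=CCBr | starting material
6 | 1-(allyloxy)-2,3,4,5-tetramethoxybenzene | C=CCOc1cc(OC)c(OC)c(OC)c1OC | intermediate
7 | 2-allyl-3,4,5,6-tetramethoxyphenol | COc1c(OC)c(OC)c(OC)c(O)c1CC=C | intermediate
8 | 1-allyl-2-(benzyloxy)-3,4,5,6-tetramethoxybenzene | COc1c(OC)c(OC)c(OC)c(OCc2ccccc2)c1CC=C | intermediate
9 | 3-[2-(benzyloxy)-3,4,5,6-tetramethoxyphenyl]propane-1,2-diol, racemic (formed in the flask) | COc1c(OC)c(OC)c(OC)c(OCc2ccccc2)c1CC(O)CO | intermediate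
10 | 2-[2-(benzyloxy)-3,4,5,6-tetramethoxyphenyl]acetaldehyde | COc1c(OC)c(OC)c(OC)c(OCc2ccccc2)c1CC=O | intermediate
11 | 2-[2-(benzyloxy)-3,4,5,6-tetramethoxyphenyl]acetic acid | COc1c(OC)c(OC)c(OC)c(OCc2ccccc2)c1CC(=O)O | intermediate
12 | methyl 2-[2-(benzyloxy)-3,4,5,6-tetramethoxyphenyl]acetate | COc1c(OC)c(OC)c(OC)c(OCc2ccccc2)c1CC(=O)OC | intermediate
13 | dimethyl carbonate | COC(=O)OC | starting material
14 | dimethyl 2-[2-(benzyloxy)-3,4,5,6-tetramethoxyphenyl]malonate | COc1c(OC)c(OC)c(OC)c(OCc2ccccc2)c1C(C(=O)OC)C(=O)OC | intermediate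
15 | 2-[2-(benzyloxy)-3,4,5,6-tetramethoxyphenyl]propane-1,3-diol (prochiral) | COc1c(OC)c(OC)c(OC)c(OCc2ccccc2)c1C(CO)CO | intermediate
16 | vinyl acetate | CC(=O)OC=C | starting material
17 | (S)-2-[2-(benzyloxy)-3,4,5,6-tetramethoxyphenyl]-3-hydroxypropyl acetate | COc1c(OC)c(OC)c(OC)c(OCc2ccccc2)c1[C@H](COC(C)=O)CO | intermediate
18 | 2,3,4-trimethoxybenzaldehyde | COc1ccc(C=O)c(OC)c1OC | starting material
19 | 2,3,4-trimethoxyphenyl formate (formed in the flask) | COc1ccc(OC=O)c(OC)c1OC | intermediate
20 | 2,3,4-trimethoxyphenol | COc1ccc(O)c(OC)c1OC | intermediate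
21 | 6-iodo-2,3,4-trimethoxyphenol | COc1cc(I)c(O)c(OC)c1OC | intermediate
22 | (S)-2-[2-(benzyloxy)-3,4,5,6-tetramethoxyphenyl]-3-(6-iodo-2,3,4-trimethoxyphenoxy)propyl acetate | COc1c(OC)c(OC)c(OC)c(OCc2ccccc2)c1[C@H](COC(C)=O)COc1c(I)cc(OC)c(OC)c1OC | intermediate
23 | (R)-2-[2-(benzyloxy)-3,4,5,6-tetramethoxyphenyl]-3-(6-iodo-2,3,4-trimethoxyphenoxy)propan-1-ol | COc1c(OC)c(OC)c(OC)c(OCc2ccccc2)c1[C@H](CO)COc1c(I)cc(OC)c(OC)c1OC | intermediate
24 | (S)-1-(benzyloxy)-2-[1-bromo-3-(6-iodo-2,3,4-trimethoxyphenoxy)propan-2-yl]-3,4,5,6-tetramethoxybenzene | COc1c(OC)c(OC)c(OC)c(OCc2ccccc2)c1[C@H](CBr)COc1c(I)cc(OC)c(OC)c1OC | intermediate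
25 | {2-[(S)-2-(2-benzyloxy-3,4,5,6-tetramethoxyphenyl)-3-bromopropoxy]-3,4,5-trimethoxyphenyl}lithium (formed in the flask) | COc1c(OC)c(OC)c(OC)c(OCc2ccccc2)c1[C@H](CBr)COc1c([Li])cc(OC)c(OC)c1OC | intermediate
26 | (S)-3-[2-(benzyloxy)-3,4,5,6-tetramethoxyphenyl]-6,7,8-trimethoxychroman | COc1c(OC)c(OC)c(OC)c(OCc2ccccc2)c1[C@H]3COc4c(cc(OC)c(OC)c4OC)C3 | intermediate
27 | (S)-2,3,4,5-tetramethoxy-6-(6,7,8-trimethoxychroman-3-yl)phenol | COc1c(OC)c(OC)c(OC)c(O)c1[C@H]2COc3c(cc(OC)c(OC)c3OC)C2 | intermediate
28 | (S)-2,3,5-trimethoxy-6-(6,7,8-trimethoxychroman-3-yl)cyclohexa-2,5-diene-1,4-dione | COC1=C(OC)C(=O)C([C@H]2COc3c(cc(OC)c(OC)c3OC)C2)=C(OC)C1=O | target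

Total step count: 18. Longest linear sequence: 16 steps (steps 1–10 and 13–18, from 1). Iodophenol 21 takes two steps (11 and 12) on a side branch.

Steps most likely to fail

1) Step 16. The aryllithium may be protonated or butylated before it reaches C4. It may also act as a base and induce loss of HBr across C3–C4, because the carbon under attack is β-branched and shielded by ring B. The fallback closes the same C4–C4a bond from 24 without any carbanion, by nickel-catalysed intramolecular reductive cross-electrophile coupling (NiI2, 4,4'-di-tert-butyl-2,2'-bipyridine, Zn powder, NaI, DMA, 25–40 °C). Zerovalent nickel inserts into the aryl–iodine bond, and the bromide is turned into the primary C4 radical, which is one carbon away from C3 and leaves it untouched. Reductive elimination gives 26, where the route is rejoined. No new compound is made (F0).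

2) Step 10. Turnover may be slow, discrimination between the two arms may be weak, or the wrong arm may be chosen, since an aryl group substituted at both ortho positions may fit the active site poorly. The fallback sets C3 by auxiliary-controlled C–C bond formation instead of desymmetrisation, and it sets out from acid 11.
- Pivaloyl chloride and Et3N in THF at −20 °C give 2-[2-(benzyloxy)-3,4,5,6-tetramethoxyphenyl]acetic pivalic anhydride F1.
- LiCl and (S)-4-benzyloxazolidin-2-one convert this in the same flask to (S)-4-benzyl-3-{2-[2-(benzyloxy)-3,4,5,6-tetramethoxyphenyl]acetyl}oxazolidin-2-one F2.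
- The chelated titanium enolate (TiCl4, i-Pr2NEt, CH2Cl2, 0 °C) is hydroxymethylated by 1,3,5-trioxane activated by further TiCl4. Attack on the face away from the benzyl group of the auxiliary should give (S)-4-benzyl-3-{(R)-2-[2-(benzyloxy)-3,4,5,6-tetramethoxyphenyl]-3-hydroxypropanoyl}oxazolidin-2-one F3.
- Silylation (TBSCl, imidazole, DMF) gives (S)-4-benzyl-3-{(R)-2-[2-(benzyloxy)-3,4,5,6-tetramethoxyphenyl]-3-[(tert-butyldimethylsilyl)oxy]propanoyl}oxazolidin-2-one F4.
- LiBH4 (Et2O, one equivalent of MeOH, 0 °C) releases the auxiliary and gives (S)-2-[2-(benzyloxy)-3,4,5,6-tetramethoxyphenyl]-3-[(tert-butyldimethylsilyl)oxy]propan-1-ol F5.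
- Mitsunobu etherification with 21 (PPh3, DIAD, THF) gives (S)-tert-butyl{2-[2-(benzyloxy)-3,4,5,6-tetramethoxyphenyl]-3-(6-iodo-2,3,4-trimethoxyphenoxy)propoxy}dimethylsilane F6.
- TBAF in THF then returns to the route at 23.

In this sequence the former carbonyl carbon becomes C2 and the hydroxymethyl carbon becomes C4.

3) Step 13. Capture of the alkoxyphosphonium ion by a phenol hindered at both ortho positions may be slow. That leaves time for elimination toward C3 or for participation of the neighbouring acetate, and the latter would make the two arms equivalent and erode enantiopurity. The fallback separates activation from displacement. From 17, MsCl and Et3N in CH2Cl2 at 0 °C give (R)-2-[2-(benzyloxy)-3,4,5,6-tetramethoxyphenyl]-3-[(methylsulfonyl)oxy]propyl acetate F7. The preformed cesium phenoxide of 21 (Cs2CO3, DMF, 50 °C), a far stronger nucleophile than the neutral phenol, displaces the sulfonate in an SN2 reaction, and the route is rejoined at 22.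

Further compounds
F0 | step 16 | none | none
F1 | step 10 | 2-[2-(benzyloxy)-3,4,5,6-tetramethoxyphenyl]acetic pivalic anhydride | COc1c(OC)c(OC)c(OC)c(OCc2ccccc2)c1CC(=O)OC(=O)C(C)(C)C
F2 | step 10 | (S)-4-benzyl-3-{2-[2-(benzyloxy)-3,4,5,6-tetramethoxyphenyl]acetyl}oxazolidin-2-one | COc1c(OC)c(OC)c(OC)c(OCc2ccccc2)c1CC(=O)N1[C@@H](Cc2ccccc2)COC1=O
F3 | step 10 | (S)-4-benzyl-3-{(R)-2-[2-(benzyloxy)-3,4,5,6-tetramethoxyphenyl]-3-hydroxypropanoyl}oxazolidin-2-one | COc1c(OC)c(OC)c(OC)c(OCc2ccccc2)c1[C@H](CO)C(=O)N1[C@@H](Cc2ccccc2)COC1=O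
F4 | step 10 | (S)-4-benzyl-3-{(R)-2-[2-(benzyloxy)-3,4,5,6-tetramethoxyphenyl]-3-[(tert-butyldimethylsilyl)oxy]propanoyl}oxazolidin-2-one | COc1c(OC)c(OC)c(OC)c(OCc2ccccc2)c1[C@H](CO[Si](C)(C)C(C)(C)C)C(=O)N1[C@@H](Cc2ccccc2)COC1=O
F5 | step 10 | (S)-2-[2-(benzyloxy)-3,4,5,6-tetramethoxyphenyl]-3-[(tert-butyldimethylsilyl)oxy]propan-1-ol | COc1c(OC)c(OC)c(OC)c(OCc2ccccc2)c1[C@H](CO[Si](C)(C)C(C)(C)C)CO
F6 | step 10 | (S)-tert-butyl{2-[2-(benzyloxy)-3,4,5,6-tetramethoxyphenyl]-3-(6-iodo-2,3,4-trimethoxyphenoxy)propoxy}dimethylsilane | COc1c(OC)c(OC)c(OC)c(OCc2ccccc2)c1[C@H](CO[Si](C)(C)C(C)(C)C)COc1c(I)cc(OC)c(OC)c1OC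
F7 | step 13 | (R)-2-[2-(benzyloxy)-3,4,5,6-tetramethoxyphenyl]-3-[(methylsulfonyl)oxy]propyl acetate | COc1c(OC)c(OC)c(OC)c(OCc2ccccc2)c1[C@H](COC(C)=O)COS(C)(=O)=O
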